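## Retrosynthetic overview

1. Structural feature: the only ring is the cyclohexane C1–C6 (C1 = quaternary carbinol bearing C7H2OBz, C2 = CHOH, C3/C4 = CH2, C5 = CHOBz, C6 = CHOH). O2, O1, O6 and O5 lie on four contiguous carbons on alternating faces, which is the conduritol B pattern. Without C7 this pattern has a C2 axis through the midpoints of C1–C6 and C3–C4, and C2/C5 are the allylic carbons of a C3=C4 alkene.
2. Endgame: O7–Bz ⇒ O2–Bz (acyl shift); C1–O1 and C7–O7 ⇒ exocyclic C1=C7 (osmylation); C1=C7 ⇒ C1 ketone (methylenation) ⇒ monosilylated homotopic C1/C6 diol.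
3. Key disconnection: the C2–OBz and C5–OBz bonds ⇒ racemic conduritol B tetrakis(trichloroethyl carbonate) plus benzoate, by palladium-catalysed dynamic kinetic asymmetric allylic substitution.
4. The racemic tetracarbonate ⇒ 1,4-benzoquinone (bromination, reduction, acetolysis, methanolysis, acylation).
5. Ring order: no ring is formed. The carbocycle of benzoquinone is carried through to the target.

Key step: step 7

Convention: target numbering is used throughout. The ring is drawn with C1→C2→…→C6 clockwise; β = toward the viewer, α = away. The target is 1β-OH, 1α-CH2OBz, 2α-OH, 5β-OBz, 6α-OH, which is (1S,2R,5R,6S) in this numbering. Compounds 2–6 and 8 are racemic and are drawn in the target series.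

Assumption: the sense of induction is taken from the behaviour of this ligand family with cyclohex-2-enyl esters; transposed to 8, the (R,R) ligand should send the nucleophile to the allyl terminus that becomes C2 with an α C–O bond. If correlation of 11 shows the opposite sense, the equally available (S,S) ligand is used and nothing else changes.

## Route

Step 1
Reactants: 1 1,4-benzoquinone
Product: 2 rac-trans-5,6-dibromocyclohex-2-ene-1,4-dione (1β,6α-dibromide)
Conditions: Br2 (1.0 equiv), CH2Cl2, 0 °C
Reagents that add atoms: bromine, BrBr
Why: Electrophilic anti addition of bromine (bromonium opening) to one of the two equivalent C=C bonds sets the two C–Br centres trans and should stop there, because the remaining alkene is still flanked by two carbonyl groups and is further deactivated by the halogens.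

Step 2
Reactants: 2 rac-trans-5,6-dibromocyclohex-2-ene-1,4-dione
Product: 3 rac-(1R*,4R*,5S*,6S*)-5,6-dibromocyclohex-2-ene-1,4-diol (2α-OH, 1β-Br, 6α-Br, 5β-OH)
Conditions: NaBH4, Et2O/H2O, 0 °C
Reagents that add atoms: none
Why: In this borohydride 1,2-reduction of both carbonyl groups, hydride adds along the axial trajectory of the half-chair with both bromines equatorial, so each new hydroxyl comes out equatorial and trans to its neighbouring bromine, while the cold two-phase medium suppresses loss of HBr and aromatisation.

Step 3
Reactants: 3 rac-dibromodiol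
Product: 4 rac-dibromodiol diacetate (2α,5β-diacetoxy-1β,6α-dibromocyclohex-3-ene)
Conditions: Ac2O, pyridine, 0 °C → rt
Reagents that add atoms: acetic anhydride, CC(=O)OC(C)=O
Why: Pyridine-promoted O-acylation touches no stereocentre and installs the participating groups needed in the next step.

Step 4
Reactants: 4 rac-dibromodiol diacetate
Product: 5 rac-conduritol B tetraacetate (2α,1β,6α,5β-tetraacetoxycyclohex-3-ene)
Conditions: KOAc, AcOH/Ac2O, reflux
Reagents that add atoms: potassium acetate, CC(=O)[O-].[K+]
Why: In this acetolysis with anchimeric assistance, each bromide is expelled by the trans-vicinal acetate to give a cis-fused acetoxonium ion that external acetate opens with a second inversion, so both C–Br carbons are substituted with overall retention and the all-trans tetraacetate should result, to be freed from isomers by recrystallisation.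

Step 5
Reactants: 5 rac-conduritol B tetraacetate
Product: 6 rac-conduritol B (cyclohex-3-ene-2α,1β,6α,5β-tetrol)
Conditions: NaOMe (cat.), MeOH, rt
Reagents that add atoms: none
Why: Zemplén transesterification removes the four acetates with catalytic alkoxide and breaks no ring C–O bond.

Step 6
Reactants: 6 rac-conduritol B; 7 2,2,2-trichloroethyl chloroformate
Product: 8 rac-conduritol B tetrakis(2,2,2-trichloroethyl carbonate)
Conditions: 7 (excess), pyridine, DMAP (cat.), CH2Cl2, 0 °C → rt
Reagents that add atoms: 2,2,2-trichloroethyl chloroformate (7), ClC(=O)OCC(Cl)(Cl)Cl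
Why: Chloroformate acylation of all four secondary hydroxyls touches no stereocentre and gives carbonates whose leaving-group ability, better than that of acetates, should let both enantiomers ionize in step 7.

Step 7
Reactants: 8 rac-conduritol B tetrakis(2,2,2-trichloroethyl carbonate); 9 sodium benzoate
Product: 11 (1R,2S,3S,4R)-conduritol B 1,4-dibenzoate 2,3-bis(2,2,2-trichloroethyl carbonate) (2α,5β-dibenzoate; single enantiomer), via C2 monobenzoate tris(trichloroethyl carbonate) 10 (not isolated)
Conditions: [Pd(η3-C3H5)Cl]2 (2.5 mol %), (1R,2R)-N,N'-bis[2-(diphenylphosphino)benzoyl]cyclohexane-1,2-diamine (7.5 mol %), PhCO2Na (2.5 equiv), (n-C6H13)4NBr, CH2Cl2/H2O, rt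
Reagents that add atoms: sodium benzoate (9), [Na+].[O-]C(=O)c1ccccc1
Why: Zerovalent palladium, formed in situ from [Pd(η3-C3H5)Cl]2 and the diphosphine, displaces an allylic carbonate (at C2 or C5) from the face anti to the leaving group, which then loses CO2; the resulting C2–C3–C4 π-allyl cation has a mirror plane through C3 and C6 (O1 and O5 on the palladium face, O6 opposite), so both enantiomers of 8 funnel into the same meso intermediate. Benzoate adds anti to palladium and the chiral pocket of the ligand makes the two enantiotopic termini unequal, so attack at the favoured terminus creates the 2α C–O bond and at the same stroke defines which ring atoms become C1, C6 and C5, which means the ligand alone controls the absolute configuration of all four oxygenated centres of 10 (net retention for the matched enantiomer of 8, allylic transposition for the mismatched one). Ionization of the remaining allylic carbonate at C5 gives a C3–C4–C5 π-allyl that is related to the first by the C2 axis of the skeleton and differs only in one spectator acyl group, so the same ligand preference should send benzoate to C5 rather than C3 and give the C2-symmetric 2α,5β-dibenzoate 11. The closest known reaction type is the palladium-catalysed dynamic kinetic asymmetric allylic substitution of conduritol B tetraesters and tetracarbonates with carboxylate nucleophiles; two C–O bonds are formed and no ring is closed. Chemoselectivity is secured by the substrate, since only the C2 and C5 carbonates are allylic, the C1 and C6 carbonates cannot ionize, the trichloroethyl carbonate leaves well enough for the mismatched enantiomer to ionize too, and the allylic benzoates of 11 are much poorer leaving groups that, if they do ionize, are returned to 11 by the same ligand bias. The two-phase medium with the ammonium salt supplies soluble benzoate steadily and protonates the trichloroethoxide that is released.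

Step 8
Reactants: 11 conduritol B 1,4-dibenzoate 2,3-bis(trichloroethyl carbonate)
Product: 12 2α,5β-dibenzoyloxy-1β,6α-bis(2,2,2-trichloroethoxycarbonyloxy)cyclohexane
Conditions: KO2CN=NCO2K, AcOH, CH2Cl2/MeOH, 0 °C → rt
Reagents that add atoms: none
Why: Diimide reduction (concerted syn transfer of two hydrogens to the cis-disubstituted C3=C4 bond) is chosen because, unlike catalytic hydrogenation, it should hydrogenolyse neither the allylic benzoates nor the C–Cl bonds, and it forms no stereocentre.

Step 9
Reactants: 12 saturated dibenzoate bis(carbonate)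
Product: 13 2α,5β-dibenzoyloxycyclohexane-1β,6α-diol (C2-symmetric)
Conditions: Zn dust, AcOH/THF, rt
Reagents that add atoms: none
Why: Reductive fragmentation of the trichloroethyl carbonates by zinc (two-electron reduction, β-elimination of chloride, decarboxylation) runs in a weakly acidic medium in which benzoates should neither cleave nor migrate.

Step 10
Reactants: 13 dibenzoate diol
Product: 14 2α,5β-dibenzoyloxy-6α-(tert-butyldimethylsilyloxy)cyclohexan-1β-ol
Conditions: TBSOTf (1.0 equiv), 2,6-lutidine, CH2Cl2, −78 °C
Reagents that add atoms: tert-butyldimethylsilyl triflate, CC(C)(C)[Si](C)(C)OS(=O)(=O)C(F)(F)F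
Why: In this silyl ether formation O1 and O6 are exchanged by the C2 axis, so the first silylation gives one compound whichever hydroxyl reacts and the second is retarded by the bulky new neighbour; the silyl group later prevents over-oxidation, ketol isomerisation and a benzoyl shift from O5 to O6.

Step 11
Reactants: 14 monosilyl ether
Product: 15 (2α)-benzoyloxy-(5β)-benzoyloxy-(6α)-silyloxycyclohexan-1-one (ketone at C1)
Conditions: Dess–Martin periodinane, CH2Cl2, 0 °C → rt
Reagents that add atoms: none
Why: Dess–Martin oxidation converts the single free secondary alcohol into the ketone without base, which should avoid epimerisation at C2 and C6 and E1cB loss of the C5 benzoate.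

Step 12
Reactants: 15 ketone
Product: 16 1-methylene-2α,5β-dibenzoyloxy-6α-(tert-butyldimethylsilyloxy)cyclohexane
Conditions: Zn, CH2Br2, TiCl4, THF (reagent pre-formed, −40 → 5 °C), then 15, CH2Cl2, 0 °C → rt
Reagents that add atoms: dibromomethane, BrCBr
Why: In the Takai–Lombardo methylenation the weakly basic, oxophilic gem-dimetallic methylene reagent adds to ketones far faster than to esters and is the standard choice for enolisable, base-sensitive ketones, so C7 should be installed without epimerisation or β-elimination.

Step 13
Reactants: 16 exocyclic alkene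
Product: 17 1α-hydroxymethyl-2α,5β-dibenzoyloxy-6α-(tert-butyldimethylsilyloxy)cyclohexan-1β-ol
Conditions: OsO4 (cat.), NMO, acetone/H2O, rt
Reagents that add atoms: osmium tetroxide, O=[Os](=O)(=O)=O; N-methylmorpholine N-oxide, C[N+]1([O-])CCOCC1; water, O
Why: In this Upjohn syn dihydroxylation, OsO4 should approach the exocyclic alkene of the all-equatorial chair from the equatorial (β) side, away from the axial hydrogens on C3 and C5, as is usual for methylenecyclohexanes, so that O1 becomes equatorial (β, trans to O2 and O6) and C7 axial (α), which sets C1.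

Step 14
Reactants: 17 diol
Product: 18 [1β,2α-dihydroxy-5β-benzoyloxy-6α-(tert-butyldimethylsilyloxy)cyclohexyl]methyl benzoate
Conditions: DBU (cat.), CH2Cl2, rt
Reagents that add atoms: none
Why: This base-catalysed intramolecular O→O acyl migration passes through a six-membered cyclic orthoacid anion (axial C7 and equatorial O2 are gauche) and runs under thermodynamic control, in which the primary ester is favoured over the crowded secondary ester next to quaternary C1, a tertiary O1 ester is disfavoured, and the C5 benzoate has no free neighbouring hydroxyl because O6 is silylated.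

Step 15
Reactants: 18 silyl ether
Product: 19 [(1S,2R,5R,6S)-5-benzoyloxy-1,2,6-trihydroxycyclohexyl]methyl benzoate (target)
Conditions: HF·pyridine, THF, 0 °C → rt
Reagents that add atoms: none
Why: Fluoride-mediated desilylation in an acidic medium, driven by the strong Si–F bond, frees O6 without generating alkoxides, so the benzoates on O5 and O7 should stay in place.

## Compound list

1 | 1,4-benzoquinone | O=C1C=CC(=O)C=C1 | starting material
2 | rac-trans-5,6-dibromocyclohex-2-ene-1,4-dione (one enantiomer drawn) | Br[C@H]1C(=O)C=CC(=O)[C@@H]1Br | intermediate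
3 | rac-(1R*,4R*,5S*,6S*)-5,6-dibromocyclohex-2-ene-1,4-diol (one enantiomer drawn) | Br[C@H]1[C@H](O)C=C[C@@H](O)[C@@H]1Br | intermediate
4 | rac-dibromodiol diacetate (one enantiomer drawn) | Br[C@H]1[C@H](OC(C)=O)C=C[C@@H](OC(C)=O)[C@@H]1Br | intermediate
5 | rac-conduritol B tetraacetate (one enantiomer drawn) | CC(=O)O[C@H]1[C@H](OC(C)=O)C=C[C@@H](OC(C)=O)[C@@H]1OC(C)=O | intermediate
6 | rac-conduritol B (one enantiomer drawn) | O[C@H]1[C@H](O)C=C[C@@H](O)[C@@H]1O | intermediate
7 | 2,2,2-trichloroethyl chloroformate | ClC(=O)OCC(Cl)(Cl)Cl | starting material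
8 | rac-conduritol B tetrakis(2,2,2-trichloroethyl carbonate) (one enantiomer drawn) | ClC(Cl)(Cl)COC(=O)O[C@H]1[C@H](OC(=O)OCC(Cl)(Cl)Cl)C=C[C@@H](OC(=O)OCC(Cl)(Cl)Cl)[C@@H]1OC(=O)OCC(Cl)(Cl)Cl | intermediate
9 | sodium benzoate | [Na+].[O-]C(=O)c1ccccc1 | starting material
10 | conduritol B 2α-monobenzoate 1β,6α,5β-tris(2,2,2-trichloroethyl carbonate) (not isolated) | ClC(Cl)(Cl)COC(=O)O[C@H]1[C@H](OC(=O)c2ccccc2)C=C[C@@H](OC(=O)OCC(Cl)(Cl)Cl)[C@@H]1OC(=O)OCC(Cl)(Cl)Cl | intermediate
11 | (1R,2S,3S,4R)-conduritol B 1,4-dibenzoate 2,3-bis(2,2,2-trichloroethyl carbonate) | ClC(Cl)(Cl)COC(=O)O[C@H]1[C@H](OC(=O)c2ccccc2)C=C[C@@H](OC(=O)c2ccccc2)[C@@H]1OC(=O)OCC(Cl)(Cl)Cl | intermediate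
12 | 2α,5β-dibenzoyloxy-1β,6α-bis(2,2,2-trichloroethoxycarbonyloxy)cyclohexane | ClC(Cl)(Cl)COC(=O)O[C@H]1[C@H](OC(=O)c2ccccc2)CC[C@@H](OC(=O)c2ccccc2)[C@@H]1OC(=O)OCC(Cl)(Cl)Cl | intermediate
13 | 2α,5β-dibenzoyloxycyclohexane-1β,6α-diol | O[C@H]1[C@H](OC(=O)c2ccccc2)CC[C@@H](OC(=O)c2ccccc2)[C@@H]1O | intermediate
14 | 2α,5β-dibenzoyloxy-6α-(tert-butyldimethylsilyloxy)cyclohexan-1β-ol | O[C@H]1[C@H](OC(=O)c2ccccc2)CC[C@@H](OC(=O)c2ccccc2)[C@@H]1O[Si](C)(C)C(C)(C)C | intermediate
15 | 2α,5β-dibenzoyloxy-6α-(tert-butyldimethylsilyloxy)cyclohexan-1-one | O=C1[C@H](OC(=O)c2ccccc2)CC[C@@H](OC(=O)c2ccccc2)[C@@H]1O[Si](C)(C)C(C)(C)C | intermediate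
16 | 1-methylene-2α,5β-dibenzoyloxy-6α-(tert-butyldimethylsilyloxy)cyclohexane | C=C1[C@H](OC(=O)c2ccccc2)CC[C@@H](OC(=O)c2ccccc2)[C@@H]1O[Si](C)(C)C(C)(C)C | intermediate
17 | 1α-hydroxymethyl-2α,5β-dibenzoyloxy-6α-(tert-butyldimethylsilyloxy)cyclohexan-1β-ol | OC[C@]1(O)[C@H](OC(=O)c2ccccc2)CC[C@@H](OC(=O)c2ccccc2)[C@@H]1O[Si](C)(C)C(C)(C)C | intermediate
18 | [1β,2α-dihydroxy-5β-benzoyloxy-6α-(tert-butyldimethylsilyloxy)cyclohexyl]methyl benzoate | O=C(OC[C@]1(O)[C@H](O)CC[C@@H](OC(=O)c2ccccc2)[C@@H]1O[Si](C)(C)C(C)(C)C)c1ccccc1 | intermediate
19 | [(1S,2R,5R,6S)-5-benzoyloxy-1,2,6-trihydroxycyclohexyl]methyl benzoate | O=C(OC[C@]1(O)[C@H](O)CC[C@@H](OC(=O)c2ccccc2)[C@@H]1O)c1ccccc1 | target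

## Step count and risks

Total step count: 15. Longest linear sequence: 15 steps (1 → 19); 7 and 9 enter as purchased reagents.

**Step 7.**
- What may go wrong: ionization of the mismatched enantiomer may be too slow, so that the process degrades to a kinetic resolution. Terminus selection in the second substitution may be imperfect, which would give vicinal dibenzoate and erode the enantiomeric purity.
- Fallback: it sets out from 4 and returns at 13, obtaining the absolute configuration by resolution and forming both C–OBz bonds by epoxide opening.
  - Lipase-catalysed enantioselective hydrolysis of 4 (pH 7 buffer) splits the racemate into a diol and a residual diacetate of opposite configuration. The fraction of the required series (directly, or after acid methanolysis) is (1S,4S,5R,6R)-5,6-dibromocyclohex-2-ene-1,4-diol F1.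
  - KOH in Et2O closes both trans-bromohydrins (double intramolecular Williamson reaction) to enantiopure anti-benzene dioxide F2, with the C1–C2 oxirane β and the C5–C6 oxirane α.
  - Benzoic acid with catalytic tetrabutylammonium benzoate opens each vinyl oxirane at its allylic carbon (C2, C5) with inversion, giving the target-series conduritol B 1,4-dibenzoate F3.
  - Diimide reduction as in step 8 then gives 13.

**Step 13.**
- What may go wrong: osmylation may take place on the axial (α) face, or may be sluggish at the alkene flanked by two bulky equatorial groups, so that C1 is set with poor facial selectivity.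

**Step 12.**
- What may go wrong: enolisation toward C6 followed by loss of the C5 benzoate, reductive cleavage of the C2–O bond of the α-benzoyloxy ketone by residual zinc, or failure of the bulky reagent to add to the hindered carbonyl.
- Fallback: it sets out from 15 and returns at 16 by a two-stage Peterson olefination.
  - Me3SiCH2Li/CeCl3 (THF, −78 °C) is a non-basic organocerium reagent that should add to the ketone in preference to the benzoates. It gives the β-hydroxysilane F4, whose C1 configuration is of no consequence.
  - BF3·OEt2 (CH2Cl2, 0 °C) then induces elimination to 16.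

Further compounds
F1 | step 7 | (1S,4S,5R,6R)-5,6-dibromocyclohex-2-ene-1,4-diol | Br[C@@H]1[C@@H](O)C=C[C@H](O)[C@H]1Br
F2 | step 7 | anti-benzene dioxide (C1–C2 oxirane β, C5–C6 oxirane α, C3=C4) | C1=C[C@@H]2O[C@@H]2[C@H]3O[C@@H]13
F3 | step 7 | conduritol B 1,4-dibenzoate, target series (2α,5β-dibenzoyloxycyclohex-3-ene-1β,6α-diol) | O[C@H]1[C@H](OC(=O)c2ccccc2)C=C[C@@H](OC(=O)c2ccccc2)[C@@H]1O
F4 | step 12 | 1-(trimethylsilylmethyl)-2α,5β-dibenzoyloxy-6α-(tert-butyldimethylsilyloxy)cyclohexan-1-ol (C1 epimers) | C[Si](C)(C)CC1(O)[C@H](OC(=O)c2ccccc2)CC[C@@H](OC(=O)c2ccccc2)[C@@H]1O[Si](C)(C)C(C)(C)C
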